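**Strategy.** The route rests on disconnecting the C3''=C4'' cis-olefin of the 2,2-dimethyl-2H-pyran (ring D), which is fused to ring B through the C2' oxygen and C3'. Ring-closing olefin metathesis between a vinyl group on C3' and a 1,1-dimethylallyl ether on the C2' oxygen closes ring D in one operation and fixes, by construction, which oxygen and which carbon of ring B carry the pyran. The precursor is a 1-bromo-2-(1,1-dimethylallyloxy)-3-vinyl-4-(methoxymethoxy)benzene, made by fluoride displacement and Wittig methylenation. The resulting bromochromene is joined to a 6-prenylchroman-4-one by ketone α-arylation; transfer hydrogenation with dynamic kinetic resolution sets C3, and radical deoxygenation removes the C4 oxygen.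

Key step: step 5

Remark: isoflavan locants are used for the target (O1, C2–C8a for rings C and A, primes for ring B, double primes for pyran ring D); chromene and chromanone intermediates carry their own locants.

**Fragment B (ring B with ring D)**

Step 1
Reactants: 1 4-bromo-3-fluorophenol
Product: 2 1-bromo-2-fluoro-4-(methoxymethoxy)benzene
Conditions: MOMCl, K2CO3, acetone, 0 °C to rt
Reagents that add atoms: chloromethyl methyl ether, COCCl
Why: O-alkylation of the phenoxide (MOM ether formation) installs a group that directs the metalation of step 2 and is stable to the bases, organometallics and radicals used later.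

Step 2
Reactants: 2 1-bromo-2-fluoro-4-(methoxymethoxy)benzene
Product: 4 3-bromo-2-fluoro-6-(methoxymethoxy)benzaldehyde, via aryllithium 3 (not isolated)
Conditions: LDA, THF, −78 °C; DMF, −78 to 0 °C; then H2O
Reagents that add atoms: N,N-dimethylformamide, CN(C)C=O
Why: Directed ortho-metalation with an amide base (no bromine–lithium exchange) should remove the proton between F and OMOM, the site activated by both groups, and formylation with DMF gives the aldehyde; −78 °C avoids loss of LiF to an aryne.

Step 3
Reactants: 4 3-bromo-2-fluoro-6-(methoxymethoxy)benzaldehyde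
Product: 5 3-bromo-6-(methoxymethoxy)-2-[(2-methylbut-3-en-2-yl)oxy]benzaldehyde
Conditions: 2-methylbut-3-en-2-ol, NaH, THF/DMF, 0 °C; then 4, 0 °C to rt
Reagents that add atoms: 2-methylbut-3-en-2-ol, CC(C)(O)C=C
Why: Nucleophilic aromatic substitution (SNAr) of the fluoride, activated by the ortho formyl group and the ortho bromine, by a tertiary alkoxide that has no α-hydrogen to reduce the aldehyde; bromide and OMOM are not leaving groups under these conditions.

Step 4
Reactants: 5 3-bromo-6-(methoxymethoxy)-2-[(2-methylbut-3-en-2-yl)oxy]benzaldehyde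
Product: 6 1-bromo-3-ethenyl-4-(methoxymethoxy)-2-[(2-methylbut-3-en-2-yl)oxy]benzene
Conditions: Ph3PCH3Br, KOtBu, THF, 0 °C to rt
Reagents that add atoms: methyltriphenylphosphonium bromide, C[P+](c1ccccc1)(c1ccccc1)c1ccccc1.[Br-]
Why: Wittig methylenation with the unstabilised ylide converts the hindered but non-enolisable aldehyde into the styrene without touching the aryl bromide or the allylic ether.

Step 5
Reactants: 6 1-bromo-3-ethenyl-4-(methoxymethoxy)-2-[(2-methylbut-3-en-2-yl)oxy]benzene
Product: 7 8-bromo-5-(methoxymethoxy)-2,2-dimethyl-2H-chromene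
Conditions: second-generation Grubbs catalyst RuCl2(=CHPh)(PCy3)(H2IMes) (3 mol%), CH2Cl2 (0.01 M), 40 °C
Reagents that add atoms: none
Why: Ring-closing olefin metathesis by the Chauvin mechanism: the ruthenium benzylidene exchanges onto the more accessible styrenyl vinyl group, the new alkylidene adds intramolecularly in a [2+2] sense to the 1,1-dimethylallyl olefin, and cycloreversion of the ruthenacyclobutane releases the chromene while ethene escapes. The closest known reaction type is the metathesis of 2-vinylaryl 1,1-dimethylallyl ethers to 2,2-dimethyl-2H-chromenes. The six-membered ring D is closed by forming the C3=C4 bond of the chromene (C3''=C4'' of the target); no stereocentre is created and the Z geometry is enforced by the ring. The step needs ring closure to win over intermolecular metathesis, which the gem-dimethyl group (Thorpe–Ingold effect), the reluctance of the hindered tertiary allylic olefin to homodimerise, and high dilution should secure. The position of the pyran on ring B (oxygen on the carbon next to C–Br, olefin carbon on the carbon between the two oxygens) is already fixed by the fluoride and formyl positions of 4; the aryl bromide and MOM ether are inert to the carbene, and 40 °C stays below the onset of Claisen-type rearrangement of the ether.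

**Fragment A (rings A and C)**

Step 6
Reactants: 8 7-hydroxychroman-4-one
Product: 9 6-bromo-7-hydroxychroman-4-one
Conditions: NBS (1.0 equiv), MeCN, 0 °C
Reagents that add atoms: N-bromosuccinimide, O=C1CCC(=O)N1Br
Why: Electrophilic aromatic bromination should go to C6, which is ortho to the 7-OH, para to O1 and less hindered than C8 between the two oxygens.

Step 7
Reactants: 9 6-bromo-7-hydroxychroman-4-one
Product: 10 6-bromo-7-(methoxymethoxy)chroman-4-one
Conditions: MOMCl, K2CO3, acetone, rt
Reagents that add atoms: chloromethyl methyl ether, COCCl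
Why: O-alkylation of the acidic vinylogous-acid phenol (MOM ether formation) under mild carbonate conditions that do not enolise the ketone.

Step 8
Reactants: 10 6-bromo-7-(methoxymethoxy)chroman-4-one
Product: 11 7-(methoxymethoxy)-6-(3-methylbut-2-en-1-yl)chroman-4-one
Conditions: tributyl(3-methylbut-2-en-1-yl)stannane, Pd(PPh3)4 (5 mol%), DMF, 90 °C
Reagents that add atoms: tributyl(3-methylbut-2-en-1-yl)stannane, CCCC[Sn](CCCC)(CCCC)CC=C(C)C
Why: Stille coupling of the aryl bromide with the prenylstannane should give mainly the linear prenyl arene by reductive elimination at the less substituted allyl terminus, and it tolerates the ketone.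

**Union and end game**

Step 9
Reactants: 11 7-(methoxymethoxy)-6-(3-methylbut-2-en-1-yl)chroman-4-one; 7 8-bromo-5-(methoxymethoxy)-2,2-dimethyl-2H-chromene
Product: 12 rac-3-[5-(methoxymethoxy)-2,2-dimethyl-2H-chromen-8-yl]-7-(methoxymethoxy)-6-(3-methylbut-2-en-1-yl)chroman-4-one
Conditions: Pd2(dba)3 (2.5 mol%), P(t-Bu)3·HBF4 (6 mol%), NaOtBu, toluene, 70 °C
Reagents that add atoms: none
Why: Palladium-catalysed ketone α-arylation: the enolate at C3, the only enolisable position, couples with the arylpalladium bromide from 7, and the more acidic product is held as its enolate, which should suppress diarylation; because ring D is already closed, no pendant olefin is available for a competing intramolecular Heck reaction.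

Step 10
Reactants: 12 rac-3-[5-(methoxymethoxy)-2,2-dimethyl-2H-chromen-8-yl]-7-(methoxymethoxy)-6-(3-methylbut-2-en-1-yl)chroman-4-one
Product: 13 (3R,4R)-3-[5-(methoxymethoxy)-2,2-dimethyl-2H-chromen-8-yl]-7-(methoxymethoxy)-6-(3-methylbut-2-en-1-yl)chroman-4-ol
Conditions: RuCl[(R,R)-TsDPEN](p-cymene) (2 mol%), HCO2H/Et3N (1:1), EtOAc, 40 °C
Reagents that add atoms: none
Why: Noyori–Ikariya asymmetric transfer hydrogenation with dynamic kinetic resolution: the α-aryl ketone racemises through its enol under the amine base, the (R,R)-catalyst is expected to deliver hydride to the aryl ketone face that gives the (4R)-carbinol (as for chroman-4-one), and the enantiomer leading to the cis alcohol reacts faster, so C4 is set by the catalyst and C3 by the cis-selective resolution; the prenyl and chromene olefins are not reduced.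

Step 11
Reactants: 13 (3R,4R)-3-[5-(methoxymethoxy)-2,2-dimethyl-2H-chromen-8-yl]-7-(methoxymethoxy)-6-(3-methylbut-2-en-1-yl)chroman-4-ol
Product: 16 O-{(3R,4R)-3-[5-(methoxymethoxy)-2,2-dimethyl-2H-chromen-8-yl]-7-(methoxymethoxy)-6-(3-methylbut-2-en-1-yl)chroman-4-yl} S-methyl carbonodithioate, via sodium alkoxide 14 (not isolated), via sodium xanthate 15 (not isolated)
Conditions: NaH, THF, 0 °C; CS2; MeI, 0 °C to rt
Reagents that add atoms: carbon disulfide, S=C=S; iodomethane, CI
Why: Xanthate formation (first stage of a Barton–McCombie deoxygenation) under basic, non-ionising conditions; the aryl group at C3 is cis to the oxygen, so no syn β-hydrogen is available for Chugaev elimination.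

Step 12
Reactants: 16 O-{(3R,4R)-3-[5-(methoxymethoxy)-2,2-dimethyl-2H-chromen-8-yl]-7-(methoxymethoxy)-6-(3-methylbut-2-en-1-yl)chroman-4-yl} S-methyl carbonodithioate
Product: 17 (3R)-3-[5-(methoxymethoxy)-2,2-dimethyl-2H-chromen-8-yl]-7-(methoxymethoxy)-6-(3-methylbut-2-en-1-yl)chromane
Conditions: Bu3SnH, Et3B, air, toluene, rt
Reagents that add atoms: none
Why: Barton–McCombie radical deoxygenation: the stannyl radical adds to C=S, β-scission gives the C4 benzylic radical and hydrogen transfer from the stannane gives the methylene; a radical is chosen because a C4 cation would be trapped by the neighbouring pyran oxygen of ring D, and C3 is not touched.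

Step 13
Reactants: 17 (3R)-3-[5-(methoxymethoxy)-2,2-dimethyl-2H-chromen-8-yl]-7-(methoxymethoxy)-6-(3-methylbut-2-en-1-yl)chromane
Product: 18 (3R)-3-(5-hydroxy-2,2-dimethyl-2H-chromen-8-yl)-6-(3-methylbut-2-en-1-yl)chroman-7-ol
Conditions: HCl (1 M in MeOH), rt; NaHCO3 quench
Reagents that add atoms: none
Why: Acid-catalysed acetal exchange with methanol (MOM cleavage) frees both phenols under dilute acid at room temperature, conditions under which ortho-prenylphenols and 2,2-dimethylchromenes are expected to survive; C3 is not epimerisable.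

**Compound list**

1 | 4-bromo-3-fluorophenol | Oc1ccc(Br)c(F)c1 | starting material
2 | 1-bromo-2-fluoro-4-(methoxymethoxy)benzene | COCOc1ccc(Br)c(F)c1 | intermediate
3 | [3-bromo-2-fluoro-6-(methoxymethoxy)phenyl]lithium | [Li]c1c(F)c(Br)ccc1OCOC | intermediate (not isolated)
4 | 3-bromo-2-fluoro-6-(methoxymethoxy)benzaldehyde | O=Cc1c(F)c(Br)ccc1OCOC | intermediate
5 | 3-bromo-6-(methoxymethoxy)-2-[(2-methylbut-3-en-2-yl)oxy]benzaldehyde | O=Cc1c(OC(C)(C)C=C)c(Br)ccc1OCOC | intermediate
6 | 1-bromo-3-ethenyl-4-(methoxymethoxy)-2-[(2-methylbut-3-en-2-yl)oxy]benzene | C=Cc1c(OC(C)(C)C=C)c(Br)ccc1OCOC | intermediate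
7 | 8-bromo-5-(methoxymethoxy)-2,2-dimethyl-2H-chromene | COCOc1ccc(Br)c2OC(C)(C)C=Cc12 | intermediate
8 | 7-hydroxychroman-4-one | O=C1CCOc2cc(O)ccc12 | starting material
9 | 6-bromo-7-hydroxychroman-4-one | O=C1CCOc2cc(O)c(Br)cc12 | intermediate
10 | 6-bromo-7-(methoxymethoxy)chroman-4-one | O=C1CCOc2cc(OCOC)c(Br)cc12 | intermediate
11 | 7-(methoxymethoxy)-6-(3-methylbut-2-en-1-yl)chroman-4-one | O=C1CCOc2cc(OCOC)c(CC=C(C)C)cc12 | intermediate
12 | rac-3-[5-(methoxymethoxy)-2,2-dimethyl-2H-chromen-8-yl]-7-(methoxymethoxy)-6-(3-methylbut-2-en-1-yl)chroman-4-one (racemate) | CC(C)=CCc1cc2c(cc1OCOC)OCC(c1ccc(OCOC)c3c1OC(C)(C)C=C3)C2=O | intermediate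
13 | (3R,4R)-3-[5-(methoxymethoxy)-2,2-dimethyl-2H-chromen-8-yl]-7-(methoxymethoxy)-6-(3-methylbut-2-en-1-yl)chroman-4-ol (cis) | CC(C)=CCc1cc2c(cc1OCOC)OC[C@@H](c1ccc(OCOC)c3c1OC(C)(C)C=C3)[C@H]2O | intermediate
14 | sodium (3R,4R)-3-[5-(methoxymethoxy)-2,2-dimethyl-2H-chromen-8-yl]-7-(methoxymethoxy)-6-(3-methylbut-2-en-1-yl)chroman-4-olate | CC(C)=CCc1cc2c(cc1OCOC)OC[C@@H](c1ccc(OCOC)c3c1OC(C)(C)C=C3)[C@H]2[O-].[Na+] | intermediate (not isolated)
15 | sodium O-{(3R,4R)-3-[5-(methoxymethoxy)-2,2-dimethyl-2H-chromen-8-yl]-7-(methoxymethoxy)-6-(3-methylbut-2-en-1-yl)chroman-4-yl} carbonodithioate | CC(C)=CCc1cc2c(cc1OCOC)OC[C@@H](c1ccc(OCOC)c3c1OC(C)(C)C=C3)[C@H]2OC(=S)[S-].[Na+] | intermediate (not isolated)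
16 | O-{(3R,4R)-3-[5-(methoxymethoxy)-2,2-dimethyl-2H-chromen-8-yl]-7-(methoxymethoxy)-6-(3-methylbut-2-en-1-yl)chroman-4-yl} S-methyl carbonodithioate | CC(C)=CCc1cc2c(cc1OCOC)OC[C@@H](c1ccc(OCOC)c3c1OC(C)(C)C=C3)[C@H]2OC(=S)SC | intermediate
17 | (3R)-3-[5-(methoxymethoxy)-2,2-dimethyl-2H-chromen-8-yl]-7-(methoxymethoxy)-6-(3-methylbut-2-en-1-yl)chromane | CC(C)=CCc1cc2c(cc1OCOC)OC[C@@H](c1ccc(OCOC)c3c1OC(C)(C)C=C3)C2 | intermediate
18 | (3R)-3-(5-hydroxy-2,2-dimethyl-2H-chromen-8-yl)-6-(3-methylbut-2-en-1-yl)chroman-7-ol | CC(C)=CCc1cc2c(cc1O)OC[C@@H](c1ccc(O)c3c1OC(C)(C)C=C3)C2 | target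

**Step count**

Total: 13 steps. Longest linear sequence: 10 steps (steps 1–5, then 9–13); fragment A takes 3 steps (6–8).

**Steps most likely to fail**

1. Step 9 (ketone α-arylation). The alkoxide base at 70 °C may open the chromanone enolate by retro-oxa-Michael elimination, and oxidative addition and reductive elimination may be slow with the electron-rich, ortho-alkoxy bromide, so that decomposition of the ketone outruns coupling. The fallback sets out from 11 and avoids a free enolate at elevated temperature. Kinetic silylation (LiHMDS, TMSCl, THF, −78 °C) should give trimethyl{[7-(methoxymethoxy)-6-(3-methylbut-2-en-1-yl)-2H-chromen-4-yl]oxy}silane F3. Fluoride-promoted palladium-catalysed arylation of this silyl enol ether with 7 (Pd(OAc)2, P(t-Bu)3, Bu3SnF, toluene, 80 °C) then returns to the route at 12.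

2. Step 3 (SNAr with the tertiary alkoxide). Attack at the C–F carbon, flanked by bromine and the formyl group, may be sterically retarded, so that reversible addition to the aldehyde and subsequent hydride-transfer side reactions dominate. The fallback sets out from 4 and forms the ether bond at the tertiary carbon instead of at the arene. Hydroxide displacement of fluoride (KOH, DMSO/H2O, 60 °C, then dilute HCl) should give 3-bromo-2-hydroxy-6-(methoxymethoxy)benzaldehyde F1. Copper-catalysed O-propargylation (3-chloro-3-methylbut-1-yne, CuCl2 cat., DBU, MeCN, 0 °C) then gives 3-bromo-6-(methoxymethoxy)-2-[(2-methylbut-3-yn-2-yl)oxy]benzaldehyde F2. Semi-hydrogenation (H2, Pd/CaCO3 poisoned with Pb(OAc)2, quinoline, EtOAc) returns to the route at 5.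

3. Step 11 (xanthate formation, together with its use in step 12). The electron-rich benzylic C4–O bond of the xanthate may ionise, leading to O-to-S rearrangement or to capture of the cation by the ring D oxygen with loss of the pyran. The fallback sets out from 13 and uses a poorer leaving group with single-electron reduction. Acylation (4-methylbenzoyl chloride, pyridine, DMAP, CH2Cl2, 0 °C) should give (3R,4R)-3-[5-(methoxymethoxy)-2,2-dimethyl-2H-chromen-8-yl]-7-(methoxymethoxy)-6-(3-methylbut-2-en-1-yl)chroman-4-yl 4-methylbenzoate F4. Markó–Lam deoxygenation (SmI2, HMPA, THF, rt) then returns to the route at 17, bypassing 16.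

**Further compounds**

F1 | step 3 | 3-bromo-2-hydroxy-6-(methoxymethoxy)benzaldehyde | O=Cc1c(O)c(Br)ccc1OCOC
F2 | step 3 | 3-bromo-6-(methoxymethoxy)-2-[(2-methylbut-3-yn-2-yl)oxy]benzaldehyde | O=Cc1c(OC(C)(C)C#C)c(Br)ccc1OCOC
F3 | step 9 | trimethyl{[7-(methoxymethoxy)-6-(3-methylbut-2-en-1-yl)-2H-chromen-4-yl]oxy}silane | C[Si](C)(C)OC1=CCOc2cc(OCOC)c(CC=C(C)C)cc12
F4 | step 11 | (3R,4R)-3-[5-(methoxymethoxy)-2,2-dimethyl-2H-chromen-8-yl]-7-(methoxymethoxy)-6-(3-methylbut-2-en-1-yl)chroman-4-yl 4-methylbenzoate | CC(C)=CCc1cc2c(cc1OCOC)OC[C@@H](c1ccc(OCOC)c3c1OC(C)(C)C=C3)[C@H]2OC(=O)c1ccc(C)cc1
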